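The constant I trusted most in the earlier runs was the one zeta shows during its feed: how quickly a flask clears the E that has gone in.

| setting | epsilon | zeta | delta | Thursday's | Saturday's | Tuesday's | Friday's | Wednesday's |
|---|---|---|---|---|---|---|---|---|
| E | 0.050 M (fed, over 1.0 h) | 0.050 M (fed, over 1.0 h) | 0.050 M (fed, over 1.0 h) | 0.012 M (fed, over 1.0 h) | 0.050 M (fed, over 1.0 h) | 0.015 M (fed, over 1.0 h) | 0.050 M (fed, over 1.0 h) | 0.050 M (fed, over 1.0 h) |
| Q | 0.024 M | 0.48 M | 0.075 M | 0.300 M | 0.0200 M | 0.0750 M | 0.300 M | 0.0750 M |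
| L | 0.50 mM | 0.50 mM | 0.18 mM | 0.50 mM | 0.15 mM | 0.15 mM | 0.12 mM | 0.50 mM |
| temperature | 5 °C | 45 °C | 5 °C | 70 °C | 80 °C | 50 °C | 10 °C | 50 °C |
| remark | run made earlier | run made earlier | run made earlier |  |  |  |  |  |
| time |  |  |  | 3.0 h | 3.0 h | 3.0 h | 3.0 h | 3.0 h |

epsilon run (percent of the E charged): time / h: J / % = 1.33: 2.1; 2.00: 3.3; 3.00: 6.2; 5.00: 8.9; 8.00: 15.0; 15.0: 22.6

zeta run (percent of the E charged): time / min: J / % = 8.00: 6.6; 12.0: 12.6; 20.0: 25.1; 30.0: 41.8; 50.0: 74.4; 90.0: 98.7

delta run (percent of the E charged): time / h: J / % = 1.33: 2.3; 4.00: 9.5; 6.00: 14.1; 10.0: 21.4; 15.0: 31.9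

(readings scatter by 0.5 percentage points)

* the flasks by amount of J, in percent of the E charged, highest first, at 3.0 h (Thursday's / Saturday's / Tuesday's / Friday's / Wednesday's)
* the amount of J, in percent of the E charged of the flask you put first, at 3.0 h
* the amount of J, in percent of the E charged of the flask you put last, at 3.0 h

- the numbers in the tables scatter by 0.5 percentage points (one standard deviation)
- percentages count the whole charge, also what has not yet gone in

In zeta the fed share ran ahead of J by 8.20% at 30.0 min and by 8.93% at 50.0 min. That gap held steady within the scatter, so J was keeping pace with the feed, and dividing the feed by the gap gave the clearing rate. I scaled that rate with L·Q. At 1.33 h epsilon stood at 2.1% and delta at 2.3%, although delta had 3.12 times the Q and epsilon 2.78 times the L. Thursday's has zeta's L, so Q alone carried the scaling: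

κ(zeta) = feed ÷ mean gap = 1.00 h⁻¹ ÷ 8.57% = 11.7 h⁻¹

κ(Thursday's) = κ(zeta) × 0.300 M ÷ 0.48 M = 7.30 h⁻¹

This κ, the share of the E present that Thursday's turns into J each hour with Q and L frozen, is its pseudo-first-order constant. It sets the start: J falls behind the feed by about 13.7% of the charge, then follows at the feed's pace.

Q could slow it. Thursday's E can use at most 4.00% of the Q, a factor of 0.960. I held L at its charge and gave no credit for going from 45 °C to 70 °C, so I treated this κ as a floor. The life 8.22 min is shorter than the 2.00 h after the feed, so the accumulated slowing hardly matters: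

lifetimes after the feed = κ × 0.960 × (time left) = 14.0

J in Thursday's at 3.0 h = >99.9%

The forecast put Thursday's > Wednesday's > Tuesday's > Friday's > Saturday's, with 99% on top and 22% at the bottom, and noted “Friday versus Saturday is close”.

The simulation gave Thursday's > Wednesday's > Tuesday's > Saturday's > Friday's, with 100% for Thursday's, 36.6% for Saturday's and 24.3% for Friday's.

    E + Q + L → J + L, rate k1*[E]*[Q]*[L]/(1 + ([E]/sat1)) (43.0 mM, k = 1200 M⁻² min⁻¹, Ea = 47.0 kJ mol⁻¹)
    (constants at 50 °C)

At the end of the feed Thursday's held 3.50% of its E, against my 13.7%. Feed over that share gives a κ of 28.5 h⁻¹, which is 3.90 times my floor. For the neighbour charged with 0.020 M of E, the Q factor becomes 0.933, so my floor κ, lower than the 28.5 h⁻¹ just reckoned, counts at least 13.6 lifetimes after its feed, and 28.5 h⁻¹ counts about 53.3. That neighbour gave 100% of J, with 93% of its Q left.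

(The data are calculated for an exercise.)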